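**Retrosynthetic overview**
1. 23 ⇒ [3,3] Cope rearrangement of the (1(10)E,4E)-germacradien-12,6-olide 22. The cyclohexane ring (C5–C10 bond) forms last, and C6 controls C5 and C10.
2. 22 ⇒ two acylations of diol lactone 17 ⇒ oxidative lactonisation (O6 onto C12) of tetraol 14. The γ-lactone forms second.
3. 14 ⇒ hydroxyl-directed diboration/oxidation of the isopropenyl group of macrocycle 12. This installs C11–O and C12–O and converts C8–B into C8–O.
4. 12 ⇒ C6–C7 bond (the farnesyl C1–C10 closure) by intramolecular allylboration of an enal. The nucleophile is a Z-1,4-bis(boronate) from enantioselective diboration of acyclic 7. The ten-membered ring forms first, and C6, C7 and C8 are set here.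
5. 7 ⇒ geranyl acetate 1 (C10) + 2-methylbut-1-en-3-yne 4 (C5).

Assumption: germacrane numbering is used throughout, and the phosphonite is defined as the enantiomer that gives the (S) C–B centre at C8.

**Step 1**
Reactants: 1 geranyl acetate
Product: 2 (2E,6E)-8-hydroxy-3,7-dimethylocta-2,6-dien-1-yl acetate
Conditions: SeO2 (10 mol %), t-BuOOH (3 equiv), salicylic acid (10 mol %), CH2Cl2, rt
Reagents that add atoms: tert-butyl hydroperoxide CC(C)(C)OO (oxygen relayed by selenium dioxide O=[Se]=O)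
Why: Catalytic SeO2/t-BuOOH allylic oxidation (ene reaction, then [2,3]-sigmatropic shift) picks the electron-richer distal trisubstituted alkene and its E-methyl group, so the future C9 is oxygenated with the 1(10)E geometry in place and no stereocentre is involved.

**Step 2**
Reactants: 2 (2E,6E)-8-hydroxy-3,7-dimethylocta-2,6-dien-1-yl acetate
Product: 3 (2E,6E)-8-bromo-3,7-dimethylocta-2,6-dien-1-yl acetate
Conditions: CBr4, PPh3, CH2Cl2, 0 °C
Reagents that add atoms: carbon tetrabromide BrC(Br)(Br)Br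
Why: The Appel reaction converts the primary allylic alcohol by SN2 displacement of the alkoxyphosphonium ion without allylic transposition or E/Z loss, and the acetate is inert.

**Step 3**
Reactants: 3 (2E,6E)-8-bromo-3,7-dimethylocta-2,6-dien-1-yl acetate; 4 2-methylbut-1-en-3-yne
Product: 7 (2E,6E,9E)-3,7,11-trimethyldodeca-2,6,9,11-tetraen-1-ol, via dienylzirconocene chloride 5 (not isolated), via tetraene acetate 6 (not isolated)
Conditions: 4, Cp2Zr(H)Cl, THF, rt; then 3, Pd(PPh3)4 (5 mol %), 0 °C→rt; then K2CO3 (cat.), MeOH, rt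
Reagents that add atoms: 2-methylbut-1-en-3-yne C=C(C)C#C
Why: Hydrozirconation adds syn and only to the terminal alkyne of 4, the Negishi-type Pd-catalysed alkenyl–allyl coupling joins C8 to the less hindered CH2 terminus of the π-allyl from the bromide (which ionises far faster than the allylic acetate) with retention of all alkene geometries, and catalytic methanolysis of crude 6 frees the alcohol.

**Step 4**
Reactants: 7 (2E,6E,9E)-3,7,11-trimethyldodeca-2,6,9,11-tetraen-1-ol; 8 bis(pinacolato)diboron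
Product: 12 (1(10)E,4E,6S,7S,8S)-8-(pinacolatoboryl)germacra-1(10),4,11-trien-6-ol, via bis(boronate) alcohol 9 (not isolated), via bis(boronate) enal 10 (not isolated), via cyclic O-borate 11 (not isolated)
Conditions: Pt2(dba)3 (1.5 mol %), 3,5-(i-Pr)2C6H3-TADDOL-PPh (3.6 mol %; ligand enantiomer chosen for 8S), 8 (1.05 equiv), toluene, 60 °C; then DMP, pyridine, CH2Cl2, 0 °C, filtration; then syringe pump into toluene (final 1 mM), 50 °C, 36 h; aq NaHCO3 work-up
Reagents that add atoms: bis(pinacolato)diboron CC1(C)OB(OC1(C)C)B1OC(C)(C)C(C)(C)O1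
Why: Proposed new method: Pt(0)/phosphonite-catalysed enantioselective 1,4-diboration touches only the s-cis-capable 1,3-diene and sets C8 (S) together with a Z-allylboronate, Dess–Martin oxidation then unmasks the enal, and its C6 is attacked by C7 of the primary allylboronate through a closed Zimmerman–Traxler chair (Z-boronate gives the 6,7-syn, i.e. cis-lactone, array, and approach anti to the C8–B bond with H8 in the A1,3-minimised inside position gives the 7,8 relationship), so the ten-membered ring, the isopropenyl group and three contiguous stereocentres arise in one telescoped operation; the alternative attack through the secondary boronate would need a quaternary centre and an eleven-membered ring, and the closest known reaction types are the tandem diene diboration/allylboration/oxidation route to 2-vinyl-1,3-diols and the allyl-zinc or allyl-chromium macrocyclisations of farnesal-type aldehydes to germacranes.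

**Step 5**
Reactants: 12 (1(10)E,4E,6S,7S,8S)-8-(pinacolatoboryl)germacra-1(10),4,11-trien-6-ol; 8 bis(pinacolato)diboron
Product: 14 (1(10)E,4E,6S,7R,8S,11S)-germacra-1(10),4-diene-6,8,11,12-tetraol, via tris(boronate) 13 (not isolated)
Conditions: 8 (2 equiv), Cs2CO3 (30 mol %), MeOH (10 equiv), THF, 60 °C; then 30 % H2O2, 3 M NaOH, 0 °C→rt
Reagents that add atoms: hydrogen peroxide OO
Why: In this alkoxide-catalysed hydroxyl-directed diboration the C6 alkoxide binds the diboron and delivers it through a chair-like cyclic transition state to the nearby 1,1-disubstituted alkene only (the trisubstituted ring alkenes are inert to base-catalysed diboration), which gives the 1,3-syn O6/O11 relationship, i.e. 11S, after stereoretentive oxidation of all three C–B bonds, and that oxidation also turns C8–B into C8–OH with retention.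

**Step 6**
Reactants: 14 (1(10)E,4E,6S,7R,8S,11S)-germacra-1(10),4-diene-6,8,11,12-tetraol
Product: 17 (1(10)E,4E,6S,7R,8S,11S)-8,11-dihydroxygermacra-1(10),4-dien-12,6-olide, via hydroxy aldehyde 15 (not isolated), via lactol 16 (not isolated)
Conditions: Cu(MeCN)4OTf, bpy, TEMPO (10 mol % each), N-methylimidazole (20 mol %), air, MeCN, rt
Reagents that add atoms: none
Why: Cu/nitroxyl aerobic oxidative lactonisation oxidises only the primary alcohol and then the derived lactol, and ring closure takes O6 because in the crown conformer fixed by A1,3 strain (H6 eclipsing C15) O6 is gauche to C11 whereas O8 is antiperiplanar to it; no stereocentre is touched and no acid is present that could trigger transannular cyclisation.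

**Step 7**
Reactants: 17 (1(10)E,4E,6S,7R,8S,11S)-8,11-dihydroxygermacra-1(10),4-dien-12,6-olide; 18 acetic anhydride
Product: 19 (1(10)E,4E,6S,7R,8S,11S)-8-acetoxy-11-hydroxygermacra-1(10),4-dien-12,6-olide
Conditions: Ac2O (1.2 equiv), pyridine, CH2Cl2, 0 °C→rt
Reagents that add atoms: acetic anhydride CC(=O)OC(C)=O
Why: This is a chemoselective acetylation in which the secondary C8 hydroxyl reacts while the tertiary, carbonyl-flanked C11 hydroxyl is inert without a nucleophilic catalyst.

**Step 8**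
Reactants: 19 (1(10)E,4E,6S,7R,8S,11S)-8-acetoxy-11-hydroxygermacra-1(10),4-dien-12,6-olide; 20 angelic anhydride
Product: 22 (1(10)E,4E,6S,7R,8S,11S)-8-acetoxy-11-angeloyloxygermacra-1(10),4-dien-12,6-olide, via lithium alkoxide 21 (not isolated)
Conditions: LiHMDS (1.05 equiv), THF, −78 °C; then 20 (1.5 equiv), −78→0 °C
Reagents that add atoms: angelic anhydride C/C=C(/C)C(=O)OC(=O)/C(C)=C\C
Why: Acylation of the preformed tertiary lithium alkoxide by the symmetrical anhydride is a stereoconservative angeloylation, since no nucleophilic catalyst or acid is present to isomerise angelate to tiglate, one equivalent of base meets only the O–H, and O8 lying anti to C11 disfavours acetyl migration.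

**Step 9**
Reactants: 22 (1(10)E,4E,6S,7R,8S,11S)-8-acetoxy-11-angeloyloxygermacra-1(10),4-dien-12,6-olide
Product: 23 (5R,6S,7R,8S,10R,11S)-8-acetoxy-11-angeloyloxyelema-1,3-dien-12,6-olide (CNP0140071.1)
Conditions: PdCl2(PhCN)2 (20 mol %), CH2Cl2, rt
Reagents that add atoms: none
Why: The Pd(II)-catalysed Cope rearrangement (a cyclisation-induced [3,3] shift known for germacranolides) runs through the chair transition state of the crown conformer, so the E,E-diene gives trans vinyl and isopropenyl groups and C10 bonds to the C5 face anti to O6 (H6 eclipsing C15), which sets 5R and 10R, with release of ten-ring strain as the driving force.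

**Compound list**
1 | geranyl acetate | CC(C)=CCC/C(C)=C/COC(C)=O | starting material
2 | (2E,6E)-8-hydroxy-3,7-dimethylocta-2,6-dien-1-yl acetate | OC/C(C)=C/CC/C(C)=C/COC(C)=O | intermediate
3 | (2E,6E)-8-bromo-3,7-dimethylocta-2,6-dien-1-yl acetate | BrC/C(C)=C/CC/C(C)=C/COC(C)=O | intermediate
4 | 2-methylbut-1-en-3-yne | C=C(C)C#C | starting material
5 | (E)-(3-methylbuta-1,3-dienyl)zirconocene chloride (Cp drawn η1) | C=C(C)/C=C/[Zr](Cl)(C1C=CC=C1)C1C=CC=C1 | intermediate
6 | (2E,6E,9E)-3,7,11-trimethyldodeca-2,6,9,11-tetraen-1-yl acetate | C=C(C)/C=C/C/C(C)=C/CC/C(C)=C/COC(C)=O | intermediate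
7 | (2E,6E,9E)-3,7,11-trimethyldodeca-2,6,9,11-tetraen-1-ol | C=C(C)/C=C/C/C(C)=C/CC/C(C)=C/CO | intermediate
8 | bis(pinacolato)diboron | CC1(C)OB(OC1(C)C)B1OC(C)(C)C(C)(C)O1 | starting material
9 | (2E,6E,9S,10Z)-3,7,11-trimethyl-9,12-bis(pinacolatoboryl)dodeca-2,6,10-trien-1-ol | OC/C=C(C)/CC/C=C(C)/C[C@H](B1OC(C)(C)C(C)(C)O1)/C=C(C)\CB1OC(C)(C)C(C)(C)O1 | intermediate
10 | (2E,6E,9S,10Z)-3,7,11-trimethyl-9,12-bis(pinacolatoboryl)dodeca-2,6,10-trienal | O=C/C=C(C)/CC/C=C(C)/C[C@H](B1OC(C)(C)C(C)(C)O1)/C=C(C)\CB1OC(C)(C)C(C)(C)O1 | intermediate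
11 | O6-pinacol borate of 12 | C1[C@H](B2OC(C)(C)C(C)(C)O2)[C@@H](C(C)=C)[C@@H](OB2OC(C)(C)C(C)(C)O2)/C=C(C)/CC/C=C1\C | intermediate
12 | (1(10)E,4E,6S,7S,8S)-8-(pinacolatoboryl)germacra-1(10),4,11-trien-6-ol (6β-OH, 7α-H, 8α-B) | C1[C@H](B2OC(C)(C)C(C)(C)O2)[C@@H](C(C)=C)[C@@H](O)/C=C(C)/CC/C=C1\C | intermediate
13 | 8,11,12-tris(pinacolatoboryl)germacra-1(10)E,4E-dien-6-ol (11S) | C1[C@H](B2OC(C)(C)C(C)(C)O2)[C@@H]([C@](C)(B2OC(C)(C)C(C)(C)O2)CB2OC(C)(C)C(C)(C)O2)[C@@H](O)/C=C(C)/CC/C=C1\C | intermediate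
14 | (1(10)E,4E,6S,7R,8S,11S)-germacra-1(10),4-diene-6,8,11,12-tetraol | C1[C@H](O)[C@@H]([C@](C)(O)CO)[C@@H](O)/C=C(C)/CC/C=C1\C | intermediate
15 | 6,8,11-trihydroxygermacra-1(10)E,4E-dien-12-al | C1[C@H](O)[C@@H]([C@](C)(O)C=O)[C@@H](O)/C=C(C)/CC/C=C1\C | intermediate
16 | 12,6-lactol of 15 (C12 anomers) | C1[C@H](O)[C@@H]2[C@@H](OC(O)[C@@]2(C)O)/C=C(C)/CC/C=C1\C | intermediate
17 | (1(10)E,4E,6S,7R,8S,11S)-8,11-dihydroxygermacra-1(10),4-dien-12,6-olide (cis-fused lactone) | C1[C@H](O)[C@@H]2[C@@H](OC(=O)[C@@]2(C)O)/C=C(C)/CC/C=C1\C | intermediate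
18 | acetic anhydride | CC(=O)OC(C)=O | starting material
19 | (1(10)E,4E,6S,7R,8S,11S)-8-acetoxy-11-hydroxygermacra-1(10),4-dien-12,6-olide | C1[C@H](OC(C)=O)[C@@H]2[C@@H](OC(=O)[C@@]2(C)O)/C=C(C)/CC/C=C1\C | intermediate
20 | angelic anhydride, (Z,Z)-2-methylbut-2-enoic anhydride | C/C=C(/C)C(=O)OC(=O)/C(C)=C\C | starting material
21 | lithium C11-alkoxide of 19 | [Li+].C1[C@H](OC(C)=O)[C@@H]2[C@@H](OC(=O)[C@@]2(C)[O-])/C=C(C)/CC/C=C1\C | intermediate
22 | (1(10)E,4E,6S,7R,8S,11S)-8-acetoxy-11-angeloyloxygermacra-1(10),4-dien-12,6-olide | C1[C@H](OC(C)=O)[C@@H]2[C@@H](OC(=O)[C@@]2(C)OC(=O)/C(C)=C\C)/C=C(C)/CC/C=C1\C | intermediate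
23 | (5R,6S,7R,8S,10R,11S)-8-acetoxy-11-angeloyloxyelema-1,3-dien-12,6-olide | C=C[C@@]1(C)C[C@H](OC(C)=O)[C@@H]2[C@@H](OC(=O)[C@@]2(C)OC(=O)/C(C)=C\C)[C@@H]1C(=C)C | target

**Totals:** 9 steps. The longest linear sequence is 9 steps, from geranyl acetate.

**The three steps most likely to fail are 4, 5 and 6.**

The macrocyclising allylboration of step 4 may be too slow on a β,β-disubstituted enal, so that oligomers win. The fallback sets out from 7 and comes back at 12.
- Sharpless asymmetric epoxidation of 7 (Ti(OiPr)4, L-(+)-DET, t-BuOOH) gives the (2S,3S)-2,3-epoxy alcohol F1.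
- The same Pt-catalysed diboration gives the epoxy bis(boronate) alcohol F2.
- Dess–Martin oxidation gives the non-conjugated and much more electrophilic epoxy aldehyde F3.
- F3 closes at high dilution, with C7 attacking anti to the epoxide C–O bond, to the cyclic epoxy O-borate F4.
- F4 is hydrolysed on work-up to the 4,5-epoxygermacradienol boronate F5.
- Stereospecific deoxygenation with WCl6/n-BuLi restores the 4E-alkene and gives 12.

The directed diboration of step 5 may stall at the hindered isopropenyl group or give the wrong C11 epimer. The fallback sets out from 12 and comes back at 17.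
- 9-BBN hydroborates only the 1,1-disubstituted alkene and gives the bis(9-BBN) adduct F6.
- H2O2/NaOH turns F6 into the 6,8,12-triol F7.
- Cu/TEMPO/air carries F7 through the hydroxy aldehyde F8 and the lactol F9 to the 8-hydroxy-11,13-dihydrolactone F10. Its C11 epimers are irrelevant because C11 is enolised next.
- LDA (3 equiv, −78 °C) gives the dilithio alkoxide enolate F11.
- The Davis oxaziridine hydroxylates F11 on the convex lactone face, anti to C8 and syn to H7, to give 17.

The lactonisation of step 6 may close onto O8 instead of O6. The fallback sets out from 14 and comes back at 19. It forms the C6–O bond by π-allyl chemistry, which only the allylic C6 position can undergo.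
- Ac2O/pyridine gives the 6,8,12-triacetate F12.
- K2CO3/MeOH at −10 °C removes only the primary acetate and gives the 6,8-diacetate 11,12-diol F13.
- Cu/TEMPO/air gives the α-hydroxy aldehyde F14, and Pinnick oxidation gives the α-hydroxy acid F15.
- Pd(PPh3)4/Et3N ionises the C6 acetate, and the carboxylate closes on C6 with net retention (double inversion) to give 19.

**Further compounds**
F1 | step 4 | (2S,3S)-2,3-epoxide of 7 | OC[C@@H]1O[C@@]1(C)CC/C=C(C)/C/C=C/C(C)=C
F2 | step 4 | (9S,10Z)-9,12-bis(pinacolatoboryl) derivative of F1 | OC[C@@H]1O[C@@]1(C)CC/C=C(C)/C[C@H](B2OC(C)(C)C(C)(C)O2)/C=C(C)\CB2OC(C)(C)C(C)(C)O2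
F3 | step 4 | epoxy aldehyde from F2 | O=C[C@@H]1O[C@@]1(C)CC/C=C(C)/C[C@H](B2OC(C)(C)C(C)(C)O2)/C=C(C)\CB2OC(C)(C)C(C)(C)O2
F4 | step 4 | O6-pinacol borate of F5 | C1[C@H](B2OC(C)(C)C(C)(C)O2)[C@@H](C(C)=C)[C@@H](OB2OC(C)(C)C(C)(C)O2)[C@@H]2O[C@@]2(C)CC/C=C1\C
F5 | step 4 | 4,5-epoxy-8-(pinacolatoboryl)germacra-1(10)E,11-dien-6-ol | C1[C@H](B2OC(C)(C)C(C)(C)O2)[C@@H](C(C)=C)[C@@H](O)[C@@H]2O[C@@]2(C)CC/C=C1\C
F6 | step 5 | O6,C12-bis(9-BBN) adduct of 12 (C11 epimers) | C1[C@H](B2OC(C)(C)C(C)(C)O2)[C@@H](C(C)CB2C3CCCC2CCC3)[C@@H](OB2C3CCCC2CCC3)/C=C(C)/CC/C=C1\C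
F7 | step 5 | germacra-1(10)E,4E-diene-6,8,12-triol (C11 epimers) | C1[C@H](O)[C@@H](C(C)CO)[C@@H](O)/C=C(C)/CC/C=C1\C
F8 | step 5 | 6,8-dihydroxygermacra-1(10)E,4E-dien-12-al (C11 epimers) | C1[C@H](O)[C@@H](C(C)C=O)[C@@H](O)/C=C(C)/CC/C=C1\C
F9 | step 5 | 12,6-lactol of F8 | C1[C@H](O)[C@@H]2[C@@H](OC(O)C2C)/C=C(C)/CC/C=C1\C
F10 | step 5 | 8-hydroxygermacra-1(10)E,4E-dien-12,6-olide (C11 epimers) | C1[C@H](O)[C@@H]2[C@@H](OC(=O)C2C)/C=C(C)/CC/C=C1\C
F11 | step 5 | dilithio alkoxide enolate of F10 | [Li+].[Li+].C1[C@H]([O-])[C@@H]2[C@@H](OC([O-])=C2C)/C=C(C)/CC/C=C1\C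
F12 | step 6 | 6,8,12-triacetate of 14 | C1[C@H](OC(C)=O)[C@@H]([C@](C)(O)COC(C)=O)[C@@H](OC(C)=O)/C=C(C)/CC/C=C1\C
F13 | step 6 | 6,8-diacetate of 14 | C1[C@H](OC(C)=O)[C@@H]([C@](C)(O)CO)[C@@H](OC(C)=O)/C=C(C)/CC/C=C1\C
F14 | step 6 | 6,8-diacetoxy-11-hydroxygermacra-1(10)E,4E-dien-12-al | C1[C@H](OC(C)=O)[C@@H]([C@](C)(O)C=O)[C@@H](OC(C)=O)/C=C(C)/CC/C=C1\C
F15 | step 6 | 6,8-diacetoxy-11-hydroxygermacra-1(10)E,4E-dien-12-oic acid | C1[C@H](OC(C)=O)[C@@H]([C@](C)(O)C(=O)O)[C@@H](OC(C)=O)/C=C(C)/CC/C=C1\C
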